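Amounts are the point here: south, south-east and south-west start from the same charge of starting material, and what counts is how much of it stands as ring at the end.

| flask | starting material | temperature | remark | time |
|---|---|---|---|---|
| dawn | 2.8 M | 20 °C | run made earlier |  |
| winter | 2.8 M | 45 °C | run made earlier |  |
| south | 2.0 M | 65 °C |  | 10 min |
| south-east | 2.0 M | 45 °C |  | 10 min |
| south-west | 2.0 M | 25 °C |  | 10 min |

| run | time / min | ring / % |
|---|---|---|
| dawn | 8.00 | 55.6 |
| dawn | 25.0 | 79.9 |
| dawn | 40.0 | 84.7 |
| dawn | 60.0 | 94.3 |
| dawn | 90.0 | 96.3 |
| dawn | 120 | 99.3 |
| winter | 2.50 | 83.3 |
| winter | 6.00 | 84.8 |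
| winter | 10.0 | 85.7 |
| winter | 15.0 | 87.9 |
| winter | 25.0 | 93.0 |
| winter | 30.0 | 91.5 |

(scatter of a reading: 1 percentage point)

* which flask leads in amount of ring, in percent of the starting material charged ("all alike" within 1.5 percentage points) (south / south-east / south-west / all alike)
* how much ring is there at the end, in percent of the starting material charged: south
* how much ring is there at the end, in percent of the starting material charged: south-east
* how much ring is there at the end, in percent of the starting material charged: south-west

- a reading or a percentage of ring counts all its forms, free or not

Time is the first setting. If a rise of ring is replaced by one exponential, the first reading of the dawn run, 55.6% after 8.00 min, gives a mean constant k of 0.101 min⁻¹. The check comes from the next reading: this exponential predicts 92.0% at 25.0 min, but the reading is 79.9%, so the exponential runs ahead of the dawn run at that time.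

Temperature is the second setting. The first winter reading, 83.3% after 2.50 min, gives k = 0.716 min⁻¹, so, as read from these two scattered readings, the mean k doubles about every 8.87 K.

The amount is the setting left. Both runs stood at 2.8 M, so they show nothing about it, and k is carried unchanged to 2.0 M, which is a risk.

The mean half-life, the time in which the unreacted share halves on this single exponential, is then 4.62 min for south-west. My reckoning from it is 77.7% ring at 10 min. In south-east the mean half-life is 0.968 min, well below the time allowed, so the winter reading of 85.7% at 10.0 min serves as the estimate there. No earlier run shows ring at the temperature of south.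

The forecast reads two routes, “a fast direct one, and a slow one through a reservoir”. It gives 92% for south, 85% for south-east and 64% for south-west, with south leading. Its south-west figure lies 14 percentage points below my reckoning.

The flasks give 84.1% in south, 89.1% in south-east and 77.6% in south-west, so south-east leads.

    crystals ⇌ ring, rate k1*(cs1 - [ring]) while solid is left; crystals form when [ring] > cs1 (solubility = 0.860 M, k = 16.8 min⁻¹)
    2 starting material ⇌ open dimer (K = 1.60 M⁻¹, k = 0.0540 M⁻¹ min⁻¹, Ea = 61.0 kJ mol⁻¹, ΔH = 52.0 kJ mol⁻¹)
    ring → over-reaction product (k = 3.38 × 10⁻⁴ min⁻¹, Ea = 90.0 kJ mol⁻¹)
    starting material → ring (k = 0.321 min⁻¹, Ea = 87.0 kJ mol⁻¹)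
    (constants at 25 °C)

In south-west the mean half-life of 4.62 min lies between two times of the flask: by its step into ring, starting material has a half-life of 2.2 min at 1.82 min, while the step between starting material and open dimer, taken by itself, relaxes, both ways together, with a half-life of 13.3 min at 10.0 min, when 18.0% of the charge stands as open dimer. Carried to the neighbouring flask, south-west run at 10 °C, the mean half-life becomes 14.9 min and gives 37.2% ring, where that flask holds 33.0%.

The readings were generated by integration with made-up constants.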